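If the free catalyst had a fixed turnover number, a larger charge of starting material would stop at a lower percentage, so I test that on these runs.

| setting | Sunday's | Thursday's | flask |
|---|---|---|---|
| starting material | 0.67 M | 1.5 M | 1.0 M |
| gas phase | 200 mM (held) | 200 mM (held) | 200 mM (held) |
| free catalyst | 5 mM | 5 mM | 5.0 mM |
| remark | run made earlier | run made earlier |  |
| time |  |  | 10 d |

- Sunday's (time / d: product / %): 2.08: 58; 4.00: 84; 6.00: 90; 8.00: 95; 10.0: 97; 12.0: 95
- Thursday's (time / d: product / %): 0.833: 17; 2.50: 42; 4.00: 66; 6.00: 86; 10.0: 92; 12.0: 97

(each reading ± 1.5 percentage points)

- at the start none of the gas phase is in solution

- oak: doubling the transfer coefficient of the gas phase, all else as stated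
- ash: doubling the amount of free catalyst, all else as stated
- elm: doubling the saturation concentration of gas phase, all else as stated

- how much product there is at 10 d, in percent of the starting material charged
- the change that raises the amount of product at 10 d, in percent of the starting material charged most ("none" if none brings more than 2 percentage points) (oak / ash / elm / none)
- amount of product at 10 d, in percent of the starting material charged, after ash

Does the stop follow the charge? The late readings 97% and 95% of Sunday's run and 97% of Thursday's agree within the scatter of 1.5 percentage points, yet each free catalyst made about 130 products on Sunday and 291 on Thursday. So these two runs show no fixed count.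

What then? I write the balance of the free catalyst, charged in a smaller amount than the starting material. I suppose that it works at first order in starting material, dies at a pace blind to starting material, and meets the gas once in each step. Time and gas then cancel, and ln(charged/left) of the starting material grows in step with the catalyst lost. The late readings give a = 0.661 mM⁻¹: this is the catalyst reach, the growth of ln(charged/left) per amount of free catalyst lost.

Where does this flask stand? With c = 5.0 mM charged, a gives a stop near 96.3%. At 10 d the runs read 97% and 92%, so I commit to about 94.5%.

What moves it? On my supposition oak and elm change the pace, not the stop. Ash doubles c and lifts the stop to 99.9%, so I choose ash.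

The forecast gives 95% (92.5% to 97%), names elm, and puts ash at 97% (95% to 99.5%), holding that doubling catalyst “speeds the approach but can't move an equilibrium”. We part on the choice.

The simulation gives 95.4%, and ash is best, adding 4.4 points against 0.45 points for oak and 1 point for elm; after ash the flask reaches 99.8%.

    gas phase ⇌ dissolved gas, rate k1*(csat - [dissolved gas]) (kL = 2.30 × 10⁻⁵ s⁻¹)
    dissolved gas + free catalyst → spent catalyst (k = 2.10 × 10⁻⁵ M⁻¹ s⁻¹)
    starting material + dissolved gas + free catalyst → free catalyst + product (k = 0.0140 M⁻² s⁻¹)

At 2.08 d the flask's free catalyst has a half-life of 4.5 d by its loss to spent catalyst, shorter than the 10 d allowed, and at 10.0 d 7.63% of the charge is still free. The reach, applied to the 92.4% lost, gives 4.72% of the starting material left, and the flask holds 4.6%. A neighbour flask, the same but with 1.30 mM of free catalyst, has by the reach a stop at 57.7%. Computed, it holds 56.0% of product at 10.0 d, with 5.30% of its catalyst still free.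

The numbers in the tables were generated by integration for an exercise.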